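**Retrosynthetic overview**
- The last bond made is the enol ether C–O bond: CuI-catalysed coupling of the ring A carbinol with a (Z)-vinyl iodide that carries ring B, followed by fluoride desilylation.
- The feature the route rests on: on ring A the C7 methoxy oxygen is ortho to C6, which bears the carbinol carbon C1'. The other ortho carbon, C5, lies next to the ring fusion carbon C4a. The carbinol can therefore deliver silicon, and then oxygen, to C7 through a temporary five-membered oxasilole (C1', O, Si, C7, C6).
- Without the C7 oxygen, the pyran ring comes from para-substituted 1-(4-hydroxyphenyl)ethanone, whose two ortho carbons are equivalent, so no linear/angular question arises.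
- Ring order: pyran ring (step 2), temporary oxasilole ring (step 5, opened in step 6). Ring B is bought as 2-bromo-5-methylphenol and joined to C2 of propargyl alcohol by anti-arylmagnesiation, which also fixes the Z geometry.

Key step: step 5

Remark: chromene numbering O1, C2 … C8a is used and the carbinol carbon is C1'. cod is 1,5-cyclooctadiene (C8H12). TsDPEN is the monoanion of N-tosyl-1,2-diphenylethane-1,2-diamine. Compounds 11, 12, 21 and 22 are acid-labile, so everything after step 6 is run and worked up under neutral or basic conditions.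

**Route**

Step 1
Reactants: 1 1-(4-hydroxyphenyl)ethanone; 2 3-chloro-3-methylbut-1-yne
Product: 3 1-{4-[(2-methylbut-3-yn-2-yl)oxy]phenyl}ethanone
Conditions: DBU, CuCl2 (cat.), MeCN, 0 °C to rt
Reagents that add atoms: none
Why: Copper-catalysed O-propargylation of a phenol by a tertiary propargylic chloride is the standard entry to 1,1-dimethylpropargyl aryl ethers and works well with electron-poor phenols.

Step 2
Reactants: 3 1-{4-[(2-methylbut-3-yn-2-yl)oxy]phenyl}ethanone
Product: 6 1-(2,2-dimethyl-2H-chromen-6-yl)ethanone, via allenylphenol 4 (not isolated), via ortho-quinone methide 5 (not isolated)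
Conditions: 1,2-dichlorobenzene, 180 °C
Reagents that add atoms: none
Why: Aromatic propargyl Claisen rearrangement, 1,5-hydrogen shift and 6π oxa-electrocyclisation close the pyran ring, and since the acetyl group is para to the oxygen both ortho carbons are equivalent, so only the 6-acetyl chromene can form.

Step 3
Reactants: 6 1-(2,2-dimethyl-2H-chromen-6-yl)ethanone
Product: 7 (S)-1-(2,2-dimethyl-2H-chromen-6-yl)ethanol
Conditions: RuCl[(S,S)-TsDPEN](p-cymene) (1 mol%), HCO2H/Et3N (5:2), 30 °C
Reagents that add atoms: none
Why: Noyori asymmetric transfer hydrogenation of an aryl methyl ketone, in which the (S,S)-TsDPEN ruthenium hydride should deliver hydride to the face that gives the S carbinol and should leave the C3=C4 double bond untouched.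

Step 4
Reactants: 7 (S)-1-(2,2-dimethyl-2H-chromen-6-yl)ethanol; 8 diethylsilane
Product: 9 (S)-diethyl[1-(2,2-dimethyl-2H-chromen-6-yl)ethoxy]silane
Conditions: [Ir(OMe)(cod)]2 (0.05 mol%), Et2SiH2 (1.2 equiv), THF, rt; volatiles removed, crude 9 used directly
Reagents that add atoms: none
Why: Iridium-catalysed dehydrogenative Si–O coupling of a secondary alcohol with a dihydrosilane should stop at the monoalkoxy hydrosilane with a slight excess of silane, and no bond at C1' is touched.

Step 5
Reactants: 9 (S)-diethyl[1-(2,2-dimethyl-2H-chromen-6-yl)ethoxy]silane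
Product: 10 (S)-benzoxasilole: a 1,1-diethyl-3-methyl-1,3-dihydro-2,1-benzoxasilole ring fused across C6–C7 of the 2,2-dimethyl-2H-chromene, with Si on C7 and the CH(CH3)–O carbon on C6
Conditions: [Ir(OMe)(cod)]2 (1 mol%), 1,10-phenanthroline (2.5 mol%), norbornene (1.2 equiv), THF, 80 °C
Reagents that add atoms: none
Why: An iridium silyl complex formed from the Si–H bond of 9 under phenanthroline ligation cleaves the C7–H bond that the C1'–O–Si tether holds within reach, norbornene takes up the two hydrogen atoms as norbornane, and C–Si reductive elimination releases 10; this is the known iridium-catalysed, hydroxyl-directed dehydrogenative ortho C–H silylation of benzylic hydrosilyl ethers. The oxasilole ring (C1', O, Si, C7, C6) closes at the Si–C7 bond by contraction of a six-membered iridacycle onto the aromatic carbon. No stereocentre is formed, and the S centre at C1' is a spectator because none of its bonds is touched. The step needs C7 over C5: C5 is flanked by the ring-fusion carbon C4a and its vinyl arm, whereas C7 has only C8–H beside it, and this silylation is known to choose the less hindered ortho carbon of meta-substituted substrates. It also needs the C3=C4 double bond to survive; that bond is cis-disubstituted, conjugated and has no allylic hydrogen through which it could isomerise, and the strained norbornene should intercept the iridium hydride first.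

Step 6
Reactants: 10 (S)-benzoxasilole
Product: 11 (S)-6-(1-hydroxyethyl)-2,2-dimethyl-2H-chromen-7-ol
Conditions: aq. H2O2 (30%), KHCO3, THF/MeOH, rt; neutral work-up
Reagents that add atoms: hydrogen peroxide, OO
Why: Tamao–Fleming oxidation, in which hydroperoxide adds to the alkoxy-activated silicon, the aryl group migrates from Si to O at C7, and hydrolysis of the Si–O bonds should free the phenol and the unchanged S carbinol.

Step 7
Reactants: 11 (S)-6-(1-hydroxyethyl)-2,2-dimethyl-2H-chromen-7-ol
Product: 12 (S)-1-(7-methoxy-2,2-dimethyl-2H-chromen-6-yl)ethanol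
Conditions: MeI, K2CO3, acetone, rt
Reagents that add atoms: iodomethane, CI
Why: Williamson methylation that should be selective for the phenoxide, since K2CO3 deprotonates the phenol but not the secondary benzylic alcohol.

Step 8
Reactants: 13 2-bromo-5-methylphenol
Product: 14 1-bromo-2-(methoxymethoxy)-4-methylbenzene
Conditions: MOMCl, iPr2NEt, CH2Cl2, 0 °C to rt
Reagents that add atoms: chloromethyl methyl ether, COCCl
Why: Acetal protection of the phenol as its MOM ether, which survives Grignard formation and does not undergo silyl-type migration to the ortho carbanion.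

Step 9
Reactants: 14 1-bromo-2-(methoxymethoxy)-4-methylbenzene; 15 prop-2-yn-1-ol
Product: 18 (Z)-3-iodo-2-[2-(methoxymethoxy)-4-methylphenyl]prop-2-en-1-ol, via arylmagnesium bromide 16 (not isolated), via oxamagnesole chelate 17 (not isolated)
Conditions: Mg, THF, 40 °C; then 15 (0.4 equiv), CuI (10 mol%), THF/toluene, 0 to 65 °C; then I2, THF, −20 °C to rt
Reagents that add atoms: iodine, II
Why: Copper-catalysed anti-carbomagnesiation of propargyl alcohol (Duboudin reaction) places the aryl group on C2 and magnesium on C3 trans to it inside a five-membered alkoxide chelate, so iodinolysis with retention should put iodine cis to CH2OH and give the Z iodide.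

Step 10
Reactants: 18 (Z)-3-iodo-2-[2-(methoxymethoxy)-4-methylphenyl]prop-2-en-1-ol
Product: 19 2-[(Z)-3-hydroxy-1-iodoprop-1-en-2-yl]-5-methylphenol
Conditions: HCl (cat.), MeOH, 40 °C
Reagents that add atoms: none
Why: Acid-catalysed acetal exchange of the aryl MOM ether with methanol, under which the vinyl iodide and the primary allylic alcohol should be stable.

Step 11
Reactants: 19 2-[(Z)-3-hydroxy-1-iodoprop-1-en-2-yl]-5-methylphenol
Product: 20 (Z)-triisopropyl{[3-iodo-2-(4-methyl-2-{[tri(propan-2-yl)silyl]oxy}phenyl)prop-2-en-1-yl]oxy}silane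
Conditions: TIPSOTf (2.4 equiv), 2,6-lutidine, CH2Cl2, 0 °C to rt
Reagents that add atoms: triisopropylsilyl trifluoromethanesulfonate, CC(C)[Si](OS(=O)(=O)C(F)(F)F)(C(C)C)C(C)C
Why: Silylation of both hydroxyl groups with the silyl triflate; the triisopropylsilyl ethers are chosen because they should withstand Cs2CO3 at 80 °C and leave together with fluoride at the end.

Step 12
Reactants: 12 (S)-1-(7-methoxy-2,2-dimethyl-2H-chromen-6-yl)ethanol; 20 the (Z)-vinyl iodide bis-silyl ether
Product: 21 (Z)-enol ether of 12 with both ring B hydroxyls as triisopropylsilyl ethers: 7-methoxy-2,2-dimethyl-6-[(1S)-1-{[(Z)-2-(4-methyl-2-{[tri(propan-2-yl)silyl]oxy}phenyl)-3-{[tri(propan-2-yl)silyl]oxy}prop-1-en-1-yl]oxy}ethyl]-2H-chromene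
Conditions: CuI (10 mol%), 3,4,7,8-tetramethyl-1,10-phenanthroline (20 mol%), Cs2CO3, toluene, 80 °C; 20 in slight excess
Reagents that add atoms: none
Why: Copper-catalysed Ullmann-type C–O coupling of a vinyl iodide with an alcohol, which goes with retention of the alkene geometry and, because the C1'–O bond is never broken, with retention of the S centre.

Step 13
Reactants: 21 the bis-silylated (S,Z)-enol ether
Product: 22 2-{(Z)-3-hydroxy-1-[(1S)-1-(7-methoxy-2,2-dimethyl-2H-chromen-6-yl)ethoxy]prop-1-en-2-yl}-5-methylphenol (target)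
Conditions: TBAF (2.5 equiv), THF, 0 °C to rt; pH 7 buffer work-up
Reagents that add atoms: none
Why: Fluoride cleavage of the aryl and primary silyl ethers under basic, non-acidic conditions, which should spare the acid-labile enol ether, the benzylic ether and the chromene.

**Compound list**

1 | 1-(4-hydroxyphenyl)ethanone | CC(=O)c1ccc(O)cc1 | starting material
2 | 3-chloro-3-methylbut-1-yne | CC(C)(Cl)C#C | starting material
3 | 1-{4-[(2-methylbut-3-yn-2-yl)oxy]phenyl}ethanone | CC(=O)c1ccc(OC(C)(C)C#C)cc1 | intermediate
4 | 1-[4-hydroxy-3-(3-methylbuta-1,2-dien-1-yl)phenyl]ethanone (allenylphenol) | CC(=O)c1ccc(O)c(C=C=C(C)C)c1 | intermediate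
5 | (Z)-4-acetyl-6-(3-methylbut-2-en-1-ylidene)cyclohexa-2,4-dien-1-one (ortho-quinone methide) | CC(=O)C1=C/C(=C/C=C(C)C)C(=O)C=C1 | intermediate
6 | 1-(2,2-dimethyl-2H-chromen-6-yl)ethanone | CC(=O)c1ccc2OC(C)(C)C=Cc2c1 | intermediate
7 | (S)-1-(2,2-dimethyl-2H-chromen-6-yl)ethanol | CC1(C)C=Cc2cc([C@H](C)O)ccc2O1 | intermediate
8 | diethylsilane | CC[SiH2]CC | starting material
9 | (S)-diethyl[1-(2,2-dimethyl-2H-chromen-6-yl)ethoxy]silane | CC1(C)C=Cc2cc([C@H](C)O[SiH](CC)CC)ccc2O1 | intermediate
10 | (S)-benzoxasilole fused at C6–C7 of the chromene (Si on C7) | CC1(C)C=Cc2cc3[C@H](C)O[Si](CC)(CC)c3cc2O1 | intermediate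
11 | (S)-6-(1-hydroxyethyl)-2,2-dimethyl-2H-chromen-7-ol | CC1(C)C=Cc2cc([C@H](C)O)c(O)cc2O1 | intermediate
12 | (S)-1-(7-methoxy-2,2-dimethyl-2H-chromen-6-yl)ethanol | COc1cc2OC(C)(C)C=Cc2cc1[C@H](C)O | intermediate
13 | 2-bromo-5-methylphenol | Cc1ccc(Br)c(O)c1 | starting material
14 | 1-bromo-2-(methoxymethoxy)-4-methylbenzene | COCOc1cc(C)ccc1Br | intermediate
15 | prop-2-yn-1-ol | OCC#C | starting material
16 | [2-(methoxymethoxy)-4-methylphenyl]magnesium bromide | COCOc1cc(C)ccc1[Mg]Br | intermediate
17 | 4-[2-(methoxymethoxy)-4-methylphenyl]-2,5-dihydro-1,2-oxamagnesole (cyclic alkenylmagnesium alkoxide) | COCOc1cc(C)ccc1C1=C[Mg]OC1 | intermediate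
18 | (Z)-3-iodo-2-[2-(methoxymethoxy)-4-methylphenyl]prop-2-en-1-ol | I/C=C(\CO)c1ccc(C)cc1OCOC | intermediate
19 | 2-[(Z)-3-hydroxy-1-iodoprop-1-en-2-yl]-5-methylphenol | I/C=C(\CO)c1ccc(C)cc1O | intermediate
20 | (Z)-triisopropyl{[3-iodo-2-(4-methyl-2-{[tri(propan-2-yl)silyl]oxy}phenyl)prop-2-en-1-yl]oxy}silane | I/C=C(\CO[Si](C(C)C)(C(C)C)C(C)C)c1ccc(C)cc1O[Si](C(C)C)(C(C)C)C(C)C | intermediate
21 | bis(triisopropylsilyl) ether of the target, (S,Z) | COc1cc2c(cc1[C@H](C)O/C=C(\CO[Si](C(C)C)(C(C)C)C(C)C)c1ccc(C)cc1O[Si](C(C)C)(C(C)C)C(C)C)C=CC(C)(C)O2 | intermediate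
22 | 2-{(Z)-3-hydroxy-1-[(1S)-1-(7-methoxy-2,2-dimethyl-2H-chromen-6-yl)ethoxy]prop-1-en-2-yl}-5-methylphenol | COc1cc2c(cc1[C@H](C)O/C=C(\CO)c1ccc(C)cc1O)C=CC(C)(C)O2 | target

**Step count and risks**

Total step count: 13. Longest linear sequence: 9 steps (steps 1 to 7, 12 and 13, from compound 1); the ring B branch is steps 8 to 11.

Steps most likely to fail:

1. Step 5. The iridium hydride or silyl species may add to the C3=C4 double bond (hydrosilylation or reduction) faster than norbornene takes up hydrogen, or the alkene may slow the catalyst so that silylation stalls or loses its preference for C7 over C5. Fallback: give up the C–H oxygenation and bring the C7 oxygen in with the phenol, setting out from 2 and returning at 12. Commercial 3-methoxyphenol is O-alkylated with 2 (DBU, CuCl2 cat., MeCN) to 1-methoxy-3-[(2-methylbut-3-yn-2-yl)oxy]benzene F1. Thermal Claisen rearrangement and electrocyclisation (1,2-dichlorobenzene, 180 °C) should close mainly onto the less hindered ortho carbon, para to the methoxy group, to give 7-methoxy-2,2-dimethyl-2H-chromene F2. Mild Friedel–Crafts acetylation (Ac2O, ZnCl2, CH2Cl2, 0 °C) at C6, para to O1 and ortho to the methoxy group, gives 1-(7-methoxy-2,2-dimethyl-2H-chromen-6-yl)ethanone F3. Transfer hydrogenation under the conditions of step 3 then gives 12. The price is a regioisomer separation after the rearrangement and an acid-sensitive chromene in the acylation.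

2. Step 12. C–O bond formation between the hindered secondary alkoxide and the 2,2-disubstituted vinyl iodide may be slow, leaving time for loss of iodine from the alkene or for transfer of the aryl silyl group to the caesium alkoxide. Fallback: reverse the polarity of the alkene partner, setting out from 20 and returning at 21. Iodine–lithium exchange on 20 (t-BuLi, Et2O, −78 °C) and trapping with 2-isopropoxy-4,4,5,5-tetramethyl-1,3,2-dioxaborolane gives, with retention, the (Z)-alkenyl pinacol boronate F4. Oxidative Chan–Lam-type coupling of F4 (in excess) with 12 (Cu(OAc)2, Et3N, 4 Å molecular sieves, CH2Cl2, air, rt) then gives 21.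

3. Step 9. Anti-addition of the ortho-substituted aryl Grignard reagent to the propargyl alkoxide may be slow or incomplete, and the alkenylmagnesium may be protonated before iodine arrives, giving the iodine-free allylic alcohol. Fallback: build the same alkene by syn-hydrometalation and two stereoretentive substitutions, setting out from 14 and returning at 18. Palladium-catalysed hydrostannation of commercial 3-(trimethylsilyl)prop-2-yn-1-ol (Bu3SnH, PdCl2(PPh3)2, THF) should place tin on C2, syn to hydrogen, giving (E)-2-(tributylstannyl)-3-(trimethylsilyl)prop-2-en-1-ol F5. Stille coupling of F5 with 14 (Pd(PPh3)4, CuI, DMF, 50 °C) gives (Z)-2-[2-(methoxymethoxy)-4-methylphenyl]-3-(trimethylsilyl)prop-2-en-1-ol F6, in which silicon is cis to CH2OH. Iododesilylation with N-iodosuccinimide (MeCN, 0 °C), which goes with retention, then gives 18.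

**Further compounds**

F1 | step 5 | 1-methoxy-3-[(2-methylbut-3-yn-2-yl)oxy]benzene | COc1cccc(OC(C)(C)C#C)c1
F2 | step 5 | 7-methoxy-2,2-dimethyl-2H-chromene | COc1ccc2C=CC(C)(C)Oc2c1
F3 | step 5 | 1-(7-methoxy-2,2-dimethyl-2H-chromen-6-yl)ethanone | COc1cc2OC(C)(C)C=Cc2cc1C(C)=O
F4 | step 12 | (Z)-2-[2-(4-methyl-2-{[tri(propan-2-yl)silyl]oxy}phenyl)-3-{[tri(propan-2-yl)silyl]oxy}prop-1-en-1-yl]-4,4,5,5-tetramethyl-1,3,2-dioxaborolane | CC1(C)OB(/C=C(\CO[Si](C(C)C)(C(C)C)C(C)C)c2ccc(C)cc2O[Si](C(C)C)(C(C)C)C(C)C)OC1(C)C
F5 | step 9 | (E)-2-(tributylstannyl)-3-(trimethylsilyl)prop-2-en-1-ol | C[Si](C)(C)/C=C(\CO)[Sn](CCCC)(CCCC)CCCC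
F6 | step 9 | (Z)-2-[2-(methoxymethoxy)-4-methylphenyl]-3-(trimethylsilyl)prop-2-en-1-ol | C[Si](C)(C)/C=C(\CO)c1ccc(C)cc1OCOC
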